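Ring numbering, used for the same atoms throughout: C1 carries CH2OBz, C2 to C4 are the diene CH atoms, C5 is CH(OBz), C6 is CH(OH).
Retrosynthesis: the C6 hydroxyl and the C1=C2 bond are traced back, through epoxide-to-allylic-alcohol isomerisation and then epoxidation, to a C1=C6 double bond. The resulting cyclohexa-1,4-diene is cut at both ring double bonds, C3=C4 and C1=C6, by metathesis.
Enabling feature: the ring consists of two three-carbon units, C1-C2-C3 and C4-C5-C6, each with an sp3 centre (C2, C5) between two alkene carbons. The deoxy isomer of the carbocycle is therefore a skipped diene, the unstrained sink of metathesis of 1,4-dienes.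
Forward: divinylcarbinol benzoate and 2-allylallyl alcohol are joined and cyclised in one flask (the only ring closure). Oxygen is then placed on C1=C6, the primary alcohol is benzoylated, and the epoxide is isomerised to the conjugated dienol.
Stereochemistry: C5 arises racemic in the ring synthesis. Sharpless epoxidation with L-(+)-diethyl tartrate takes the (5R) enantiomer first, with oxygen anti to OBz, and sets C6. The C6-O bond is never broken afterwards, which gives the trans (5R,6R) array.

Key step: step 3

Remark on the chemistry: step 4 is a kinetic resolution, so no more than half of the racemic ring compound can be carried forward.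

Step 1
Reactants: 1 penta-1,4-dien-3-ol
Product: 2 penta-1,4-dien-3-yl benzoate
Conditions: BzCl, Et3N, DMAP (cat.), CH2Cl2, 0 °C to rt
Reagents that add atoms: benzoyl chloride, O=C(Cl)c1ccccc1
Why: DMAP-catalysed O-acylation of a secondary alcohol under mild base should leave the bis-allylic C-O bond intact, and no stereocentre arises because the two vinyl groups are equal.

Step 2
Reactants: 3 prop-2-yn-1-ol; 4 allylmagnesium bromide
Product: 5 2-methylidenepent-4-en-1-ol
Conditions: 4 (3 equiv), CuI (10 mol%), Et2O, 0 °C to rt; aq NH4Cl
Reagents that add atoms: none
Why: In this copper-catalysed, alkoxide-directed carbomagnesiation of a propargylic alcohol, the magnesium alkoxide delivers the allyl group to the internal alkyne carbon through a five-membered chelate, and protonation of the vinylmagnesium gives the 2-allyl allylic alcohol.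

Step 3
Reactants: 2 penta-1,4-dien-3-yl benzoate; 5 2-methylidenepent-4-en-1-ol
Product: 7 (±)-3-(hydroxymethyl)cyclohexa-2,5-dien-1-yl benzoate, via open-chain triene 6 (not isolated)
Conditions: 5 (3 equiv), second-generation Hoveyda-Grubbs catalyst (5 mol%), 1,4-benzoquinone (10 mol%), toluene (0.05 M), 60 °C, closed vessel
Reagents that add atoms: none
Why: The ruthenium alkylidene first exchanges with the monosubstituted alkene of 5 and, through a ruthenacyclobutane ([2+2] then retro-[2+2]), cross-couples it with one of the two equivalent vinyl groups of 2 to give triene 6 (new C3=C4 bond), after which the alkylidene formed at the remaining vinyl group closes onto the 1,1-disubstituted alkene (new C1=C6 bond), ethene leaving in each event. The closest known reaction type is tandem cross-metathesis/ring-closing metathesis, and the formation of cyclohexa-1,4-diene from skipped polyenes under metathesis conditions shows that this ring is the thermodynamic sink. The single six-membered carbocycle is closed by ring-closing metathesis, which is possible only from (Z)-6, so the ethene is kept in the closed vessel to return (E)-6 to the alkene pool by ethenolysis until it is drained through the Z isomer. C5 becomes a stereocentre when the two vinyl groups of 2 are told apart, nothing controls it here, and 7 is formed as a racemate that step 4 resolves. The step needs cross- over self-annulation: 5 offers one fast type 1 alkene and one type 3 alkene that reacts only intramolecularly, 2 offers two slowly homodimerising type 2 allylic benzoate alkenes, and 5 is used in excess. 1,4-Benzoquinone intercepts ruthenium hydrides, whose double-bond migration would lead to loss of benzoic acid and aromatisation.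

Step 4
Reactants: 7 (±)-3-(hydroxymethyl)cyclohexa-2,5-dien-1-yl benzoate
Product: 8 (1S,5R,6S)-1-(hydroxymethyl)-7-oxabicyclo[4.1.0]hept-3-en-5-yl benzoate (epoxide oxygen anti to the benzoate)
Conditions: Ti(OiPr)4 (0.2 equiv), L-(+)-diethyl tartrate (0.25 equiv), tBuOOH (0.55 equiv), 4 Å molecular sieves, CH2Cl2, -25 °C
Reagents that add atoms: tert-butyl hydroperoxide, CC(C)(C)OO
Why: In this Sharpless asymmetric epoxidation run as a kinetic resolution, the titanium tartrate complex binds the primary allylic alcohol so that only C1=C6 is epoxidised, and the face favoured by L-(+)-diethyl tartrate lies anti to the C5 benzoate only in (5R)-7, which should react first to give the (1S,5R,6S) epoxide while (5S)-7 stays behind and is removed by chromatography.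

Step 5
Reactants: 8 (1S,5R,6S)-1-(hydroxymethyl)-7-oxabicyclo[4.1.0]hept-3-en-5-yl benzoate
Product: 9 [(1S,5R,6S)-5-(benzoyloxy)-7-oxabicyclo[4.1.0]hept-3-en-1-yl]methyl benzoate
Conditions: BzCl, Et3N, DMAP (cat.), CH2Cl2, 0 °C
Reagents that add atoms: benzoyl chloride, O=C(Cl)c1ccccc1
Why: DMAP-catalysed acylation of the only free (primary) hydroxyl touches no stereocentre and blocks Payne migration of the epoxy alcohol.

Step 6
Reactants: 9 [(1S,5R,6S)-5-(benzoyloxy)-7-oxabicyclo[4.1.0]hept-3-en-1-yl]methyl benzoate
Product: 11 [(5R,6R)-5-(benzoyloxy)-6-hydroxycyclohexa-1,3-dien-1-yl]methyl benzoate, via trimethylsilyl ether 10 (not isolated)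
Conditions: TMSOTf (1.2 equiv), DBU (2.5 equiv), toluene, -20 °C to rt; then MeOH, citric acid (cat.), 0 °C
Reagents that add atoms: none
Why: In this silyl-triflate-promoted isomerisation of an epoxide to an allylic silyl ether, silylation of the epoxide oxygen weakens the tertiary C1-O bond, the amidine removes the C2 proton (allylic to C3=C4, so the conjugated diene is the favoured alkene), the C6-O bond and hence the (6R) centre stay untouched, and mild methanolysis frees the alcohol.

Compound list
1 | penta-1,4-dien-3-ol | C=CC(O)C=C | starting material
2 | penta-1,4-dien-3-yl benzoate | C=CC(OC(=O)c1ccccc1)C=C | intermediate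
3 | prop-2-yn-1-ol | C#CCO | starting material
4 | allylmagnesium bromide | C=CC[Mg]Br | starting material
5 | 2-methylidenepent-4-en-1-ol | C=CCC(=C)CO | intermediate
6 | 7-(hydroxymethyl)octa-1,4,7-trien-3-yl benzoate (racemic, E/Z mixture, not isolated) | C=CC(OC(=O)c1ccccc1)C=CCC(=C)CO | intermediate
7 | (±)-3-(hydroxymethyl)cyclohexa-2,5-dien-1-yl benzoate (racemic) | OCC1=CC(OC(=O)c2ccccc2)C=CC1 | intermediate
8 | (1S,5R,6S)-1-(hydroxymethyl)-7-oxabicyclo[4.1.0]hept-3-en-5-yl benzoate | OC[C@@]12CC=C[C@@H](OC(=O)c3ccccc3)[C@@H]1O2 | intermediate
9 | [(1S,5R,6S)-5-(benzoyloxy)-7-oxabicyclo[4.1.0]hept-3-en-1-yl]methyl benzoate | O=C(OC[C@@]12CC=C[C@@H](OC(=O)c3ccccc3)[C@@H]1O2)c1ccccc1 | intermediate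
10 | [(5R,6R)-5-(benzoyloxy)-6-(trimethylsilyloxy)cyclohexa-1,3-dien-1-yl]methyl benzoate (not isolated) | O=C(OCC1=CC=C[C@@H](OC(=O)c2ccccc2)[C@@H]1O[Si](C)(C)C)c1ccccc1 | intermediate
11 | [(5R,6R)-5-(benzoyloxy)-6-hydroxycyclohexa-1,3-dien-1-yl]methyl benzoate | O=C(OCC1=CC=C[C@@H](OC(=O)c2ccccc2)[C@@H]1O)c1ccccc1 | target

Total steps: 6. Longest linear sequence: 5 steps (3 to 5 to 7 to 8 to 9 to 11).

Steps most likely to fail

Step 3. The E-configured open-chain triene may accumulate faster than it is recycled, the partners may oligomerise, or double-bond migration may be followed by loss of benzoic acid and aromatisation. The fallback sets out from 2 and 5 and replaces the thermodynamically funnelled one-flask annulation by two separate, kinetically controlled metatheses. A cyclometalated ruthenium nitrate catalyst of the Z-selective Grubbs type (THF, rt) should join the type 1 alkene of 5 to one vinyl group of 2 to give (4Z)-7-(hydroxymethyl)octa-1,4,7-trien-3-yl benzoate F1, which is isolated. A separate ring-closing metathesis at high dilution with the second-generation Hoveyda-Grubbs catalyst and 1,4-benzoquinone (CH2Cl2, 40 °C) comes back to the route at 7.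

Step 6. Three failure modes are possible:
- Proton loss may occur from the CH2OBz group instead of C2.
- The neighbouring benzoate may capture the developing positive charge at C1.
- The dienyl benzoate may ionise, with aromatisation.

The fallback sets out from 9 and makes the alkene position unambiguous through a carbonyl group. Allylic oxidation of the C2 methylene (CrO3·3,5-dimethylpyrazole, CH2Cl2, -20 °C) should give [(1S,5R,6S)-5-(benzoyloxy)-2-oxo-7-oxabicyclo[4.1.0]hept-3-en-1-yl]methyl benzoate F3. Wharton transposition of this epoxy ketone (N2H4·H2O, AcOH, MeOH, 0 °C) turns C2 into the alkene CH, opens the C1-O bond and keeps the C6-O bond, coming back to the route at 11.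

Step 4. The rate difference between the two enantiomers may be too small, the titanium alkoxide may open the tertiary epoxide, or the bis-allylic benzoate may ionise on the Lewis acid. The fallback sets out from 7 and uses a metal-free dioxirane instead of the directed titanium system. Benzoylation (BzCl, Et3N, DMAP, CH2Cl2, 0 °C) gives racemic [3-(benzoyloxy)cyclohexa-1,4-dien-1-yl]methyl benzoate F2. Shi epoxidation run as a kinetic resolution should then epoxidise the trisubstituted C1=C6 alkene of the (5R) enantiomer anti to the benzoate. This uses the L-fructose-derived ketone (the enantiomer of the D-fructose-derived one), Oxone (KHSO5) and K2CO3 buffer in MeCN-dimethoxymethane-water at 0 °C. It comes back to the route at 9, bypassing 8.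

Further compounds
F1 | step 3 | (4Z)-7-(hydroxymethyl)octa-1,4,7-trien-3-yl benzoate (racemic) | C=CC(OC(=O)c1ccccc1)/C=C\CC(=C)CO
F2 | step 4 | [3-(benzoyloxy)cyclohexa-1,4-dien-1-yl]methyl benzoate (racemic) | O=C(OCC1=CC(OC(=O)c2ccccc2)C=CC1)c1ccccc1
F3 | step 6 | [(1S,5R,6S)-5-(benzoyloxy)-2-oxo-7-oxabicyclo[4.1.0]hept-3-en-1-yl]methyl benzoate | O=C(OC[C@@]12C(=O)C=C[C@@H](OC(=O)c3ccccc3)[C@@H]1O2)c1ccccc1
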